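**Plan**
- Cuts, in retrosynthetic order: the tertiary C–OH bond (back to an isopropenyl group) and the O7–benzyl bond; then the two bonds joining ring D to ring B, O4'–C2 and C3'–CH2, giving a 3'-iodo-4'-hydroxyisoflavone and isoprene; last, ring C at its C2 carbon (from DMF) and at the aryl–C4 ketone bond, giving phloroglucinol and 4-hydroxy-3-iodophenylacetic acid.
- Enabling feature: the dihydrofuran ring D with the 2-hydroxyprop-2-yl branch on its C2 is one five-carbon isoprene unit bridging C3' and the 4'-oxygen of a genistein ring B, so an ortho-iodophenol and isoprene map directly onto it.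
- Forward order: ring A is bought, ring C closes by acylation and formylative cyclization (step 1), O7 is benzylated (step 2), ring D is annulated (step 3), the alkene is hydrated (step 4) and the benzyl ether is removed (step 5).
- Stereochemistry: the only stereocenter, C2 of ring D (R), is set in step 3 by the chiral phosphine on palladium; steps 4 and 5 do not involve that carbon.

Key step: step 3

Assumption: the ligand enantiomer for step 3 is the one that gives (R)-2-isopropenyl-2,3-dihydrobenzofurans from simple 2-halophenols and isoprene; the remote isoflavone substituent para to the ring D oxygen is not expected to change the sense of induction.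

Step 1
Reactants: 1 phloroglucinol (anhydrous); 2 4-hydroxy-3-iodophenylacetic acid
Product: 4 3'-iodogenistein (5,7,4'-trihydroxy-3'-iodoisoflavone), via iodo deoxybenzoin 3 (not isolated)
Conditions: BF3·OEt2 (solvent), 80 °C; then DMF, MsCl, 50 to 80 °C, same flask; H2O quench
Reagents that add atoms: N,N-dimethylformamide, CN(C)C=O
Why: BF3-promoted Friedel–Crafts C-acylation of the threefold-symmetric, very electron-rich phloroglucinol can give only one deoxybenzoin, whose active methylene is then formylated by the Vilsmeier-type iminium reagent from DMF and MsCl and cyclodehydrated to the chromone (the established one-pot deoxybenzoin route to 5,7-dihydroxyisoflavones), with the aryl iodide and the ring B phenol as spectators.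

Step 2
Reactants: 4 3'-iodogenistein
Product: 5 7-benzyloxy-5,4'-dihydroxy-3'-iodoisoflavone
Conditions: BnBr (1.05 equiv), KHCO3 (1.2 equiv), DMF, 40 °C
Reagents that add atoms: benzyl bromide, BrCc1ccccc1
Why: Williamson etherification under weak-base control should go to O7, because the 7-OH (a vinylogous carboxylic acid para to the chromone carbonyl) is the phenol ionized by bicarbonate, the 5-OH is locked in a hydrogen bond to C4=O, and the 4'-OH is less acidic and flanked by iodine, in line with the known order of alkylation of genistein.

Step 3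
Reactants: 5 7-benzyloxy-5,4'-dihydroxy-3'-iodoisoflavone; 6 isoprene
Product: 7 7-benzyloxy-5-hydroxy-3-[(2R)-2-(prop-1-en-2-yl)-2,3-dihydro-1-benzofuran-5-yl]-4H-chromen-4-one
Conditions: 6 (5 equiv), Pd2(dba)3·CHCl3 (5 mol%), chiral tert-butanesulfinamide-based monophosphine L* (TY-Phos type, 20 mol%), PhONa (2 equiv), CH2Cl2, 40 °C, sealed tube
Reagents that add atoms: none
Why: Oxidative addition of zerovalent palladium to the C3'–I bond gives ArPdI(L*), which carbopalladates the unsubstituted CH=CH2 end of isoprene with the aryl group going to the terminal C4 (new C3'–CH2 bond), and the resulting η3-allyl–Pd(L*) unit over C3, C2(CH3) and C1 is attacked at C3 by the neighbouring 4'-phenoxide (new O–C2 bond of ring D), which returns zerovalent palladium. The closest known reaction type is the Larock heteroannulation of 1,3-dienes with ortho-halophenols run as an enantioselective Heck/Tsuji–Trost cascade, a process already applied to isoprene to make 2-isopropenyl-2,3-dihydrobenzofurans. Ring D closes in the 5-exo mode by allylic C–O substitution, since attack at the far allyl terminus C1 would require a seven-membered ring. The stereocenter C2 of ring D is set under control of the chiral ligand on palladium: the two faces of the allyl unit exchange through the η1 form at its CH2 terminus, so the ligand selects the diastereomeric complex that undergoes C–O bond formation, and the ligand enantiomer is chosen to give R. The step needs aryl transfer to the less substituted double bond of isoprene, secured by the lower steric demand of the CH=CH2 end, and O-alkylation by O4' alone, secured by its position ortho to the reacting carbon while O7 is benzylated and the 5-OH is held in a hydrogen bond to the C4 carbonyl.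

Step 4
Reactants: 7 7-benzyloxy-5-hydroxy-3-[(2R)-2-(prop-1-en-2-yl)-2,3-dihydro-1-benzofuran-5-yl]-4H-chromen-4-one
Product: 8 7-benzyloxy-5-hydroxy-3-[(2R)-2-(2-hydroxypropan-2-yl)-2,3-dihydro-1-benzofuran-5-yl]-4H-chromen-4-one
Conditions: Co(acac)2 (20 mol%), PhSiH3 (2.5 equiv), O2 (1 atm), THF, rt
Reagents that add atoms: dioxygen, O=O
Why: Mukaiyama hydration (hydrogen-atom transfer from a Co–H species to the 1,1-disubstituted alkene, capture of the tertiary radical by O2 and reduction of the peroxide by the silane) should give the Markovnikov tertiary alcohol, while the conjugated trisubstituted chromone double bond is much less reactive in hydrogen-atom transfer and the neighbouring stereocenter never becomes a radical, so it stays R.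

Step 5
Reactants: 8 7-benzyloxy-5-hydroxy-3-[(2R)-2-(2-hydroxypropan-2-yl)-2,3-dihydro-1-benzofuran-5-yl]-4H-chromen-4-one
Product: 9 5,7-dihydroxy-3-[(2R)-2-(2-hydroxypropan-2-yl)-2,3-dihydro-1-benzofuran-5-yl]-4H-chromen-4-one (target, CNP0200981.1)
Conditions: H2 (1 atm), 10% Pd/C, EtOAc/MeOH, rt
Reagents that add atoms: none
Why: Catalytic hydrogenolysis of the benzyl aryl ether is fast at 1 atm, whereas the vinylogous-ester C2=C3 bond of the isoflavone, the non-benzylic C2–O bond of ring D and the tertiary alcohol should not react under these mild conditions, so the stereocenter is carried through unchanged.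

**Compound list**
1 | phloroglucinol (benzene-1,3,5-triol) | Oc1cc(O)cc(O)c1 | starting material
2 | 4-hydroxy-3-iodophenylacetic acid | O=C(O)Cc1ccc(O)c(I)c1 | starting material
3 | 2-(4-hydroxy-3-iodophenyl)-1-(2,4,6-trihydroxyphenyl)ethan-1-one (iodo deoxybenzoin) | O=C(Cc1ccc(O)c(I)c1)c1c(O)cc(O)cc1O | intermediate
4 | 5,7,4'-trihydroxy-3'-iodoisoflavone (3'-iodogenistein) | O=c1c(-c2ccc(O)c(I)c2)coc2cc(O)cc(O)c12 | intermediate
5 | 7-benzyloxy-5,4'-dihydroxy-3'-iodoisoflavone | O=c1c(-c2ccc(O)c(I)c2)coc2cc(OCc3ccccc3)cc(O)c12 | intermediate
6 | isoprene (2-methylbuta-1,3-diene) | C=CC(C)=C | starting material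
7 | 7-benzyloxy-5-hydroxy-3-[(2R)-2-(prop-1-en-2-yl)-2,3-dihydro-1-benzofuran-5-yl]-4H-chromen-4-one | C=C(C)[C@H]1Cc2cc(-c3coc4cc(OCc5ccccc5)cc(O)c4c3=O)ccc2O1 | intermediate
8 | 7-benzyloxy-5-hydroxy-3-[(2R)-2-(2-hydroxypropan-2-yl)-2,3-dihydro-1-benzofuran-5-yl]-4H-chromen-4-one | CC(C)(O)[C@H]1Cc2cc(-c3coc4cc(OCc5ccccc5)cc(O)c4c3=O)ccc2O1 | intermediate
9 | 5,7-dihydroxy-3-[(2R)-2-(2-hydroxypropan-2-yl)-2,3-dihydro-1-benzofuran-5-yl]-4H-chromen-4-one | CC(C)(O)[C@H]1Cc2cc(-c3coc4cc(O)cc(O)c4c3=O)ccc2O1 | target

Total step count: 5. Longest linear sequence: 5 steps (1 and 2 to 9 through 4, 5, 7 and 8).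

**Steps most likely to fail**

Step 3. The chiral catalyst may give insufficient enantiocontrol or stall with this poorly soluble, polyoxygenated aryl iodide, for example through iodide binding to palladium weakening ligand control. The fallback sets out from 5 and 6 and obtains the stereocenter by resolution instead of catalyst control. The classical ligand-free Larock heteroannulation (Pd(OAc)2, NaOAc, n-Bu4NCl, DMF, 80 °C) should give racemic 7-benzyloxy-5-hydroxy-3-[2-(prop-1-en-2-yl)-2,3-dihydro-1-benzofuran-5-yl]-4H-chromen-4-one F1. Its enantiomers would be separated by preparative HPLC on a polysaccharide chiral stationary phase, and the R enantiomer is compound 7, where the route resumes.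

Step 2. Site selectivity may be lost through etherification at the iodophenol oxygen or double benzylation. The fallback sets out from 4 and uses an acetate relay.
- Acetylation of the two reactive phenols (Ac2O, pyridine, 0 °C; the chelated 5-OH stays free) should give 7,4'-diacetoxy-5-hydroxy-3'-iodoisoflavone F2.
- Thiolysis of the more electrophilic 7-acetate (PhSH, imidazole, N-methylpyrrolidone, 0 °C) should give 4'-acetoxy-5,7-dihydroxy-3'-iodoisoflavone F3.
- Mitsunobu benzylation of the only remaining acidic phenol (BnOH, PPh3, DIAD, THF) should give 4'-acetoxy-7-benzyloxy-5-hydroxy-3'-iodoisoflavone F4.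
- Methanolysis of the aryl acetate (K2CO3, MeOH, 0 °C) returns to compound 5.

Step 1. Iodine may be lost from the ortho-iodophenol, or transferred to phloroglucinol, in hot BF3·OEt2, which would lead to halogen-free genistein. The fallback sets out from 1 and changes the halogen handle to the acid-stable bromide.
- Purchased 3-bromo-4-hydroxyphenylacetic acid F5 is taken through the same one-pot acylation and ring closure, via 2-(3-bromo-4-hydroxyphenyl)-1-(2,4,6-trihydroxyphenyl)ethan-1-one F6 (not isolated), to 3'-bromo-5,7,4'-trihydroxyisoflavone F7.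
- Bicarbonate-controlled benzylation as in step 2 gives 7-benzyloxy-3'-bromo-5,4'-dihydroxyisoflavone F8.
- The enantioselective annulation with 6 under the step 3 conditions, for which ortho-bromophenols are standard substrates, delivers compound 7.

**Further compounds**
F1 | step 3 | racemic 7-benzyloxy-5-hydroxy-3-[2-(prop-1-en-2-yl)-2,3-dihydro-1-benzofuran-5-yl]-4H-chromen-4-one | C=C(C)C1Cc2cc(-c3coc4cc(OCc5ccccc5)cc(O)c4c3=O)ccc2O1
F2 | step 2 | 7,4'-diacetoxy-5-hydroxy-3'-iodoisoflavone | CC(=O)Oc1ccc(-c2coc3cc(OC(C)=O)cc(O)c3c2=O)cc1I
F3 | step 2 | 4'-acetoxy-5,7-dihydroxy-3'-iodoisoflavone | CC(=O)Oc1ccc(-c2coc3cc(O)cc(O)c3c2=O)cc1I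
F4 | step 2 | 4'-acetoxy-7-benzyloxy-5-hydroxy-3'-iodoisoflavone | CC(=O)Oc1ccc(-c2coc3cc(OCc4ccccc4)cc(O)c3c2=O)cc1I
F5 | step 1 | 3-bromo-4-hydroxyphenylacetic acid (purchased) | O=C(O)Cc1ccc(O)c(Br)c1
F6 | step 1 | 2-(3-bromo-4-hydroxyphenyl)-1-(2,4,6-trihydroxyphenyl)ethan-1-one (not isolated) | O=C(Cc1ccc(O)c(Br)c1)c1c(O)cc(O)cc1O
F7 | step 1 | 3'-bromo-5,7,4'-trihydroxyisoflavone | O=c1c(-c2ccc(O)c(Br)c2)coc2cc(O)cc(O)c12
F8 | step 1 | 7-benzyloxy-3'-bromo-5,4'-dihydroxyisoflavone | O=c1c(-c2ccc(O)c(Br)c2)coc2cc(OCc3ccccc3)cc(O)c12
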